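**Strategy.** Rings are lettered A to G from the 2,4,6-trihydroxyphenyl end. Everything rests on building ring C de novo. Its five contiguous oxygens (C1–O–B, C6–O–D, hydroxyls on C3, C4, C5) and its single C2–H are the imprint of a squarate plus a 1-aryloxyvinyl unit. The precursor is a racemic cyclobutenone carrying two benzyloxy groups, a MOM-capped tertiary oxygen and the 1-aryloxyvinyl group of the perbenzylated A–B dimer. Heating it forms the C2–C3 bond, closes ring C, and leaves C3–OH free and C6–O masked. The B–O–C1 ether stems from an ynol ether. Rings D, E and F–G follow by repeated Ullmann etherification of bromobenzaldehydes and Baeyer–Villiger oxidation; hydrogenolysis ends the route.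

Key step: step 11

Assumption: 2,4,6-trihydroxybenzaldehyde, 5-bromo-2,3-dihydroxybenzaldehyde, 4-bromo-2,6-difluorobenzaldehyde and 5-bromopyrogallol are taken as catalogue chemicals; the target is achiral, so no configuration has to be set.

Locants: B1 bears O–A and B5 bears O–C. C1 bears O–B, C2 is the CH, C6 bears O–D. D1 bears O–C and D4 bears O–E. E1 bears O–D, E2 is the CH, E6 bears O–F. F1 bears O–E, F4 lies para to it, F5 bears O–G.

Abbreviations:
- Bn = benzyl; MOM = methoxymethyl.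
- ArAB = 2,3-bis(benzyloxy)-5-[2,4,6-tris(benzyloxy)phenoxy]phenyl.
- ArABC = 2,3,4-tris(benzyloxy)-6-(ArAB-oxy)phenyl.
- ArABCD = 2,6-bis(benzyloxy)-4-(ArABC-oxy)phenyl.
- ArABCDE = 2,3,4-tris(benzyloxy)-6-(ArABCD-oxy)phenyl.

## Route

Step 1
Reactants: 1 2,4,6-trihydroxybenzaldehyde
Product: 2 2,4,6-tris(benzyloxy)benzaldehyde
Conditions: BnBr, K2CO3, DMF, 60 °C
Reagents that add atoms: benzyl bromide, BrCc1ccccc1
Why: Williamson etherification, in which the formyl group lowers the carbon nucleophilicity of the phloroglucinol ring so that O-benzylation should prevail over C-benzylation.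

Step 2
Reactants: 2 2,4,6-tris(benzyloxy)benzaldehyde
Product: 4 2,4,6-tris(benzyloxy)phenol, via aryl formate 3 (not isolated)
Conditions: mCPBA, CH2Cl2, 0 °C to rt; crude formate after aqueous wash, K2CO3 (cat.), MeOH–THF, rt
Reagents that add atoms: mCPBA, OOC(=O)c1cccc(Cl)c1
Why: Baeyer–Villiger oxidation in which the electron-rich trialkoxyaryl group migrates in preference to hydride, followed by transesterification of the formate.

Step 3
Reactants: 5 5-bromo-2,3-dihydroxybenzaldehyde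
Product: 6 2,3-bis(benzyloxy)-5-bromobenzaldehyde
Conditions: BnBr, K2CO3, DMF, 50 °C
Reagents that add atoms: benzyl bromide, BrCc1ccccc1
Why: Williamson etherification of both catechol hydroxyls, the chelated 2-OH included, under standard carbonate conditions.

Step 4
Reactants: 4 2,4,6-tris(benzyloxy)phenol; 6 2,3-bis(benzyloxy)-5-bromobenzaldehyde
Product: 7 2,3-bis(benzyloxy)-5-[2,4,6-tris(benzyloxy)phenoxy]benzaldehyde (A–B aldehyde)
Conditions: CuI (cat.), picolinic acid (cat.), K3PO4, DMSO, 90 °C, Ar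
Reagents that add atoms: none
Why: Ullmann diaryl ether synthesis with a ligand system that tolerates di-ortho-substituted phenols, helped by a bromide with two free ortho positions and a meta formyl group that makes it less electron-rich.

Step 5
Reactants: 7 A–B aldehyde
Product: 9 2,3-bis(benzyloxy)-5-[2,4,6-tris(benzyloxy)phenoxy]phenol (ArAB–OH), via aryl formate 8 (not isolated)
Conditions: mCPBA, CH2Cl2, 0 °C to rt; crude formate after aqueous wash, K2CO3 (cat.), MeOH–THF, rt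
Reagents that add atoms: mCPBA, OOC(=O)c1cccc(Cl)c1
Why: Baeyer–Villiger oxidation of an ortho-alkoxybenzaldehyde with aryl migration, then formate methanolysis, unmasks the B5 hydroxyl without a separate protecting group.

Step 6
Reactants: 9 ArAB–OH; 10 trichloroethylene
Product: 12 (E)-1,2-dichlorovinyl ArAB ether, via dichloroacetylene 11 (not isolated)
Conditions: K2CO3, DMF, 70 °C
Reagents that add atoms: none
Why: Base-induced loss of HCl from trichloroethylene followed by anti addition of the phenoxide is the established way from phenols to (E)-1,2-dichlorovinyl ethers.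

Step 7
Reactants: 12 (E)-1,2-dichlorovinyl ArAB ether
Product: 15 ethynyl ArAB ether, via chloroethynyl ether 13 (not isolated), via lithium acetylide 14 (not isolated)
Conditions: n-BuLi (2.5 equiv), THF, −78 to −40 °C; then H2O
Reagents that add atoms: none
Why: Dehydrochlorination, chlorine–lithium exchange and protonation form the standard conversion of dichlorovinyl ethers into terminal ynol ethers, and benzyl and diaryl ethers are inert to n-BuLi at this temperature.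

Step 8
Reactants: 15 ethynyl ArAB ether
Product: 16 tributyl[1-(ArAB-oxy)vinyl]stannane
Conditions: Bu3SnH, Pd(PPh3)4 (cat.), THF, 0 °C
Reagents that add atoms: tributyltin hydride, CCCC[SnH](CCCC)CCCC
Why: Syn hydrostannylation catalysed by zerovalent palladium, which on ynol ethers places tin on the oxygen-bearing carbon and hydrogen on the terminal carbon.

Step 9
Reactants: 17 squaric acid
Product: 18 3,4-bis(benzyloxy)cyclobut-3-ene-1,2-dione (dibenzyl squarate)
Conditions: BnOH, toluene, reflux, Dean–Stark trap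
Reagents that add atoms: benzyl alcohol, OCc1ccccc1
Why: Azeotropic Fischer-type esterification, self-catalysed by the strongly acidic squaric acid.

Step 10
Reactants: 16 tributyl[1-(ArAB-oxy)vinyl]stannane; 18 dibenzyl squarate
Product: 21 rac-4-[1-(ArAB-oxy)vinyl]-2,3-bis(benzyloxy)-4-(methoxymethoxy)cyclobut-2-en-1-one, via vinyllithium 19 (not isolated), via lithium alkoxide 20 (not isolated)
Conditions: n-BuLi, THF, −78 °C; transfer into 18, THF, −78 °C; MOMCl, −78 to 0 °C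
Reagents that add atoms: chloromethyl methyl ether, COCCl
Why: Tin–lithium exchange gives the α-oxygenated vinyllithium, which undergoes the usual 1,2-addition to one of the two equivalent squarate carbonyls, and the alkoxide is O-alkylated by the very reactive MOMCl; the new quaternary centre is racemic and is erased in step 11.

Step 11
Reactants: 21 rac-4-[1-(ArAB-oxy)vinyl]-2,3-bis(benzyloxy)-4-(methoxymethoxy)cyclobut-2-en-1-one
Product: 24 2,3-bis(benzyloxy)-4-(methoxymethoxy)-5-(ArAB-oxy)phenol (A–B–C trimer), via dienylketene 22 (not isolated), via cyclohexadienone 23 (not isolated)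
Conditions: degassed toluene (dilute), 110 °C, Ar
Reagents that add atoms: none
Why: Thermal conrotatory 4π opening of the bond between the carbonyl carbon and the sp3 carbon of 21 gives dienylketene 22, and because the MOM-oxygen donor rotates outward the 1-aryloxyvinyl group turns inward, next to the ketene. Disrotatory 6π electrocyclisation then joins the vinyl CH2 carbon to the ketene carbon (the C2–C3 bond), closing the six-membered ring C as dienone 23, which tautomerises irreversibly to phenol 24. The closest known reaction is the Moore-type ring expansion of 4-alkenyl-4-alkoxycyclobutenones made from squarate esters, which gives hydroquinone monoethers. No stereocentre is created, and the racemic quaternary carbon of 21 becomes the planar C6. The only selectivity needed is torquoselectivity, secured by the oxygen donor on the sp3 carbon, while the unsubstituted CH2 terminus fixes the lone CH between the B ether and the new hydroxyl. Dilute, oxygen-free solution should keep the ketene from intermolecular capture and the electron-rich phenol from oxidation.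

Step 12
Reactants: 24 A–B–C trimer phenol
Product: 25 1,2,3-tris(benzyloxy)-4-(methoxymethoxy)-5-(ArAB-oxy)benzene
Conditions: BnBr, K2CO3, DMF, rt
Reagents that add atoms: benzyl bromide, BrCc1ccccc1
Why: Williamson etherification of the only free phenol (C3–OH), with MOM and benzyl ethers stable to carbonate.

Step 13
Reactants: 25 1,2,3-tris(benzyloxy)-4-(methoxymethoxy)-5-(ArAB-oxy)benzene
Product: 26 2,3,4-tris(benzyloxy)-6-(ArAB-oxy)phenol (ArABC–OH)
Conditions: HCl (cat.), MeOH–THF, 45 °C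
Reagents that add atoms: none
Why: Acid-catalysed acetal exchange removes the aryl MOM ether and frees C6–OH while benzyl and diaryl ethers are untouched.

Step 14
Reactants: 27 4-bromo-2,6-difluorobenzaldehyde
Product: 28 2,6-bis(benzyloxy)-4-bromobenzaldehyde (ring D block)
Conditions: BnOH (2.1 equiv), Cs2CO3, DMF, 80 °C
Reagents that add atoms: benzyl alcohol, OCc1ccccc1
Why: Double SNAr, since both fluorides are ortho to the formyl group and leave far faster than the para bromide.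

Step 15
Reactants: 26 ArABC–OH; 28 2,6-bis(benzyloxy)-4-bromobenzaldehyde
Product: 29 2,6-bis(benzyloxy)-4-(ArABC-oxy)benzaldehyde (A–D aldehyde)
Conditions: CuI (cat.), picolinic acid (cat.), K3PO4, DMSO, 90 °C, Ar
Reagents that add atoms: none
Why: Ullmann diaryl ether synthesis between the di-ortho-substituted C6 phenol and a bromide that is sterically free and activated by its para formyl group.

Step 16
Reactants: 29 A–D aldehyde
Product: 31 2,6-bis(benzyloxy)-4-(ArABC-oxy)phenol (ArABCD–OH), via aryl formate 30 (not isolated)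
Conditions: mCPBA, CH2Cl2, 0 °C to rt; crude formate after aqueous wash, K2CO3 (cat.), MeOH–THF, rt
Reagents that add atoms: mCPBA, OOC(=O)c1cccc(Cl)c1
Why: Baeyer–Villiger oxidation of a 2,4,6-trioxygenated benzaldehyde with aryl migration, then formate methanolysis, turns the activating formyl group into the D4 hydroxyl.

Step 17
Reactants: 32 5-bromopyrogallol
Product: 33 1,2,3-tris(benzyloxy)-5-bromobenzene
Conditions: BnBr, K2CO3, DMF, 50 °C, Ar
Reagents that add atoms: benzyl bromide, BrCc1ccccc1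
Why: Williamson etherification of all three hydroxyls, run under argon because pyrogallol anions oxidise in air.

Step 18
Reactants: 33 1,2,3-tris(benzyloxy)-5-bromobenzene
Product: 36 2,3,4-tris(benzyloxy)-6-bromobenzaldehyde (ring E block), via aryllithium 34 (not isolated), via lithium hemiaminal 35 (not isolated)
Conditions: LiN(iPr)2, THF, −78 °C; DMF, −78 °C; then H2O
Reagents that add atoms: N,N-dimethylformamide, CN(C)C=O
Why: Directed ortho-lithiation at the position flanked by bromine and benzyloxy (the two such sites are equivalent) gives an aryllithium that is stable at −78 °C and is formylated by DMF.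

Step 19
Reactants: 31 ArABCD–OH; 36 2,3,4-tris(benzyloxy)-6-bromobenzaldehyde
Product: 37 2,3,4-tris(benzyloxy)-6-(ArABCD-oxy)benzaldehyde (A–E aldehyde)
Conditions: CuI (cat.), picolinic acid (cat.), K3PO4, DMSO–1,4-dioxane, 95 °C, Ar
Reagents that add atoms: none
Why: Ullmann diaryl ether synthesis in which the bromide is activated by the ortho formyl group and has hydrogen on its other side, which offsets the crowding of the 2,6-bis(benzyloxy)phenol.

Step 20
Reactants: 37 A–E aldehyde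
Product: 39 2,3,4-tris(benzyloxy)-6-(ArABCD-oxy)phenol (ArABCDE–OH), via aryl formate 38 (not isolated)
Conditions: mCPBA, CH2Cl2, 0 °C to rt; crude formate after aqueous wash, K2CO3 (cat.), MeOH–THF, rt
Reagents that add atoms: mCPBA, OOC(=O)c1cccc(Cl)c1
Why: Baeyer–Villiger oxidation of a benzaldehyde carrying oxygen at both ortho positions and at the para position, then formate methanolysis, gives the E6 hydroxyl.

Step 21
Reactants: 27 4-bromo-2,6-difluorobenzaldehyde
Product: 40 2-(benzyloxy)-4-bromo-6-fluorobenzaldehyde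
Conditions: BnOH (1.0 equiv), Cs2CO3, DMF, 0 °C to rt
Reagents that add atoms: benzyl alcohol, OCc1ccccc1
Why: SNAr with one equivalent of alcohol, where the first alkoxy group deactivates the ring so that the reaction should stop at monosubstitution.

Step 22
Reactants: 33 1,2,3-tris(benzyloxy)-5-bromobenzene
Product: 41 3,4,5-tris(benzyloxy)phenol (ring G phenol)
Conditions: Pd2(dba)3 (cat.), tBuXPhos (cat.), KOH, 1,4-dioxane–H2O, 100 °C
Reagents that add atoms: potassium hydroxide, [K+].[OH-]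
Why: Palladium-catalysed hydroxylation of an aryl bromide with hydroxide and a bulky biarylphosphine, a reaction that accepts electron-rich bromides and leaves benzyl ethers alone.

Step 23
Reactants: 40 2-(benzyloxy)-4-bromo-6-fluorobenzaldehyde; 41 3,4,5-tris(benzyloxy)phenol
Product: 42 2-(benzyloxy)-4-bromo-6-[3,4,5-tris(benzyloxy)phenoxy]benzaldehyde (F–G block)
Conditions: K2CO3, DMF, 80 °C
Reagents that add atoms: none
Why: SNAr of an unhindered phenoxide at the fluoride ortho to the formyl group, fluoride leaving much faster than the para bromide.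

Step 24
Reactants: 39 ArABCDE–OH; 42 F–G block
Product: 43 2-(benzyloxy)-4-(ArABCDE-oxy)-6-[3,4,5-tris(benzyloxy)phenoxy]benzaldehyde (A–G aldehyde)
Conditions: CuI (cat.), picolinic acid (cat.), K3PO4, DMSO–1,4-dioxane, 95 °C, Ar
Reagents that add atoms: none
Why: Ullmann diaryl ether synthesis between the hindered E6 phenol and a bromide with two free ortho positions and a para formyl activator.

Step 25
Reactants: 43 A–G aldehyde
Product: 45 2-(benzyloxy)-4-(ArABCDE-oxy)-6-[3,4,5-tris(benzyloxy)phenoxy]phenol (A–G phenol), via aryl formate 44 (not isolated)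
Conditions: mCPBA, CH2Cl2, 0 °C to rt; crude formate after aqueous wash, K2CO3 (cat.), MeOH–THF, rt
Reagents that add atoms: mCPBA, OOC(=O)c1cccc(Cl)c1
Why: Baeyer–Villiger oxidation of a 2,4,6-trioxygenated benzaldehyde with aryl migration, then formate methanolysis, installs the last oxygen (F4–OH).

Step 26
Reactants: 45 A–G phenol
Product: 46 CNP0137585.0 (target heptamer)
Conditions: H2 (1 atm), Pd(OH)2/C, THF–MeOH, rt; filtration and concentration under Ar
Reagents that add atoms: none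
Why: Global hydrogenolysis of seventeen benzyl ethers over palladium, under which diaryl ethers and the arene rings are not reduced.

## Compound list

1 | 2,4,6-trihydroxybenzaldehyde | O=Cc1c(O)cc(O)cc1O | starting material
2 | 2,4,6-tris(benzyloxy)benzaldehyde | O=Cc1c(OCc9ccccc9)cc(OCc9ccccc9)cc1OCc9ccccc9 | intermediate
3 | 2,4,6-tris(benzyloxy)phenyl formate | O=COc1c(OCc9ccccc9)cc(OCc9ccccc9)cc1OCc9ccccc9 | intermediate
4 | 2,4,6-tris(benzyloxy)phenol | Oc1c(OCc9ccccc9)cc(OCc9ccccc9)cc1OCc9ccccc9 | intermediate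
5 | 5-bromo-2,3-dihydroxybenzaldehyde | O=Cc1cc(Br)cc(O)c1O | starting material
6 | 2,3-bis(benzyloxy)-5-bromobenzaldehyde | O=Cc1cc(Br)cc(OCc9ccccc9)c1OCc9ccccc9 | intermediate
7 | 2,3-bis(benzyloxy)-5-[2,4,6-tris(benzyloxy)phenoxy]benzaldehyde | O=Cc1cc(Oc2c(OCc9ccccc9)cc(OCc9ccccc9)cc2OCc9ccccc9)cc(OCc9ccccc9)c1OCc9ccccc9 | intermediate
8 | ArAB formate | O=COc1cc(Oc2c(OCc9ccccc9)cc(OCc9ccccc9)cc2OCc9ccccc9)cc(OCc9ccccc9)c1OCc9ccccc9 | intermediate
9 | ArAB–OH, 2,3-bis(benzyloxy)-5-[2,4,6-tris(benzyloxy)phenoxy]phenol | Oc1cc(Oc2c(OCc9ccccc9)cc(OCc9ccccc9)cc2OCc9ccccc9)cc(OCc9ccccc9)c1OCc9ccccc9 | intermediate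
10 | trichloroethylene | ClC=C(Cl)Cl | starting material
11 | dichloroacetylene | ClC#CCl | intermediate
12 | (E)-1,2-dichlorovinyl ArAB ether | Cl/C=C(Cl)\Oc1cc(Oc2c(OCc9ccccc9)cc(OCc9ccccc9)cc2OCc9ccccc9)cc(OCc9ccccc9)c1OCc9ccccc9 | intermediate
13 | chloroethynyl ArAB ether | ClC#COc1cc(Oc2c(OCc9ccccc9)cc(OCc9ccccc9)cc2OCc9ccccc9)cc(OCc9ccccc9)c1OCc9ccccc9 | intermediate
14 | lithium (ArAB-oxy)acetylide | [Li]C#COc1cc(Oc2c(OCc9ccccc9)cc(OCc9ccccc9)cc2OCc9ccccc9)cc(OCc9ccccc9)c1OCc9ccccc9 | intermediate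
15 | ethynyl ArAB ether | C#COc1cc(Oc2c(OCc9ccccc9)cc(OCc9ccccc9)cc2OCc9ccccc9)cc(OCc9ccccc9)c1OCc9ccccc9 | intermediate
16 | tributyl[1-(ArAB-oxy)vinyl]stannane | C=C([Sn](CCCC)(CCCC)CCCC)Oc1cc(Oc2c(OCc9ccccc9)cc(OCc9ccccc9)cc2OCc9ccccc9)cc(OCc9ccccc9)c1OCc9ccccc9 | intermediate
17 | squaric acid | OC1=C(O)C(=O)C1=O | starting material
18 | 3,4-bis(benzyloxy)cyclobut-3-ene-1,2-dione | O=C1C(=O)C(OCc9ccccc9)=C1OCc9ccccc9 | intermediate
19 | 1-(ArAB-oxy)vinyllithium | C=C([Li])Oc1cc(Oc2c(OCc9ccccc9)cc(OCc9ccccc9)cc2OCc9ccccc9)cc(OCc9ccccc9)c1OCc9ccccc9 | intermediate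
20 | lithium 1-[1-(ArAB-oxy)vinyl]-2,3-bis(benzyloxy)-4-oxocyclobut-2-en-1-olate (racemic) | C=C(Oc1cc(Oc2c(OCc9ccccc9)cc(OCc9ccccc9)cc2OCc9ccccc9)cc(OCc9ccccc9)c1OCc9ccccc9)C3(O[Li])C(OCc9ccccc9)=C(OCc9ccccc9)C3=O | intermediate
21 | rac-4-[1-(ArAB-oxy)vinyl]-2,3-bis(benzyloxy)-4-(methoxymethoxy)cyclobut-2-en-1-one | C=C(Oc1cc(Oc2c(OCc9ccccc9)cc(OCc9ccccc9)cc2OCc9ccccc9)cc(OCc9ccccc9)c1OCc9ccccc9)C3(OCOC)C(OCc9ccccc9)=C(OCc9ccccc9)C3=O | intermediate
22 | (3Z)-2,3-bis(benzyloxy)-4-(methoxymethoxy)-5-(ArAB-oxy)hexa-1,3,5-trien-1-one | O=C=C(OCc9ccccc9)/C(OCc9ccccc9)=C(OCOC)\C(=C)Oc1cc(Oc2c(OCc9ccccc9)cc(OCc9ccccc9)cc2OCc9ccccc9)cc(OCc9ccccc9)c1OCc9ccccc9 | intermediate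
23 | 2,3-bis(benzyloxy)-4-(methoxymethoxy)-5-(ArAB-oxy)cyclohexa-2,4-dien-1-one | O=C3CC(Oc1cc(Oc2c(OCc9ccccc9)cc(OCc9ccccc9)cc2OCc9ccccc9)cc(OCc9ccccc9)c1OCc9ccccc9)=C(OCOC)C(OCc9ccccc9)=C3OCc9ccccc9 | intermediate
24 | 2,3-bis(benzyloxy)-4-(methoxymethoxy)-5-(ArAB-oxy)phenol | Oc3cc(Oc1cc(Oc2c(OCc9ccccc9)cc(OCc9ccccc9)cc2OCc9ccccc9)cc(OCc9ccccc9)c1OCc9ccccc9)c(OCOC)c(OCc9ccccc9)c3OCc9ccccc9 | intermediate
25 | 1,2,3-tris(benzyloxy)-4-(methoxymethoxy)-5-(ArAB-oxy)benzene | COCOc3c(Oc1cc(Oc2c(OCc9ccccc9)cc(OCc9ccccc9)cc2OCc9ccccc9)cc(OCc9ccccc9)c1OCc9ccccc9)cc(OCc9ccccc9)c(OCc9ccccc9)c3OCc9ccccc9 | intermediate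
26 | ArABC–OH, 2,3,4-tris(benzyloxy)-6-(ArAB-oxy)phenol | Oc3c(Oc1cc(Oc2c(OCc9ccccc9)cc(OCc9ccccc9)cc2OCc9ccccc9)cc(OCc9ccccc9)c1OCc9ccccc9)cc(OCc9ccccc9)c(OCc9ccccc9)c3OCc9ccccc9 | intermediate
27 | 4-bromo-2,6-difluorobenzaldehyde | O=Cc1c(F)cc(Br)cc1F | starting material
28 | 2,6-bis(benzyloxy)-4-bromobenzaldehyde | O=Cc1c(OCc9ccccc9)cc(Br)cc1OCc9ccccc9 | intermediate
29 | 2,6-bis(benzyloxy)-4-(ArABC-oxy)benzaldehyde | O=Cc4c(OCc9ccccc9)cc(Oc3c(Oc1cc(Oc2c(OCc9ccccc9)cc(OCc9ccccc9)cc2OCc9ccccc9)cc(OCc9ccccc9)c1OCc9ccccc9)cc(OCc9ccccc9)c(OCc9ccccc9)c3OCc9ccccc9)cc4OCc9ccccc9 | intermediate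
30 | ArABCD formate | O=COc4c(OCc9ccccc9)cc(Oc3c(Oc1cc(Oc2c(OCc9ccccc9)cc(OCc9ccccc9)cc2OCc9ccccc9)cc(OCc9ccccc9)c1OCc9ccccc9)cc(OCc9ccccc9)c(OCc9ccccc9)c3OCc9ccccc9)cc4OCc9ccccc9 | intermediate
31 | ArABCD–OH, 2,6-bis(benzyloxy)-4-(ArABC-oxy)phenol | Oc4c(OCc9ccccc9)cc(Oc3c(Oc1cc(Oc2c(OCc9ccccc9)cc(OCc9ccccc9)cc2OCc9ccccc9)cc(OCc9ccccc9)c1OCc9ccccc9)cc(OCc9ccccc9)c(OCc9ccccc9)c3OCc9ccccc9)cc4OCc9ccccc9 | intermediate
32 | 5-bromopyrogallol (5-bromobenzene-1,2,3-triol) | Oc1cc(Br)cc(O)c1O | starting material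
33 | 1,2,3-tris(benzyloxy)-5-bromobenzene | Brc1cc(OCc9ccccc9)c(OCc9ccccc9)c(OCc9ccccc9)c1 | intermediate
34 | 2,3,4-tris(benzyloxy)-6-bromophenyllithium | [Li]c1c(Br)cc(OCc9ccccc9)c(OCc9ccccc9)c1OCc9ccccc9 | intermediate
35 | lithium [2,3,4-tris(benzyloxy)-6-bromophenyl](dimethylamino)methanolate (racemic) | [Li]OC(N(C)C)c1c(Br)cc(OCc9ccccc9)c(OCc9ccccc9)c1OCc9ccccc9 | intermediate
36 | 2,3,4-tris(benzyloxy)-6-bromobenzaldehyde | O=Cc1c(Br)cc(OCc9ccccc9)c(OCc9ccccc9)c1OCc9ccccc9 | intermediate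
37 | 2,3,4-tris(benzyloxy)-6-(ArABCD-oxy)benzaldehyde | O=Cc5c(Oc4c(OCc9ccccc9)cc(Oc3c(Oc1cc(Oc2c(OCc9ccccc9)cc(OCc9ccccc9)cc2OCc9ccccc9)cc(OCc9ccccc9)c1OCc9ccccc9)cc(OCc9ccccc9)c(OCc9ccccc9)c3OCc9ccccc9)cc4OCc9ccccc9)cc(OCc9ccccc9)c(OCc9ccccc9)c5OCc9ccccc9 | intermediate
38 | ArABCDE formate | O=COc5c(Oc4c(OCc9ccccc9)cc(Oc3c(Oc1cc(Oc2c(OCc9ccccc9)cc(OCc9ccccc9)cc2OCc9ccccc9)cc(OCc9ccccc9)c1OCc9ccccc9)cc(OCc9ccccc9)c(OCc9ccccc9)c3OCc9ccccc9)cc4OCc9ccccc9)cc(OCc9ccccc9)c(OCc9ccccc9)c5OCc9ccccc9 | intermediate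
39 | ArABCDE–OH, 2,3,4-tris(benzyloxy)-6-(ArABCD-oxy)phenol | Oc5c(Oc4c(OCc9ccccc9)cc(Oc3c(Oc1cc(Oc2c(OCc9ccccc9)cc(OCc9ccccc9)cc2OCc9ccccc9)cc(OCc9ccccc9)c1OCc9ccccc9)cc(OCc9ccccc9)c(OCc9ccccc9)c3OCc9ccccc9)cc4OCc9ccccc9)cc(OCc9ccccc9)c(OCc9ccccc9)c5OCc9ccccc9 | intermediate
40 | 2-(benzyloxy)-4-bromo-6-fluorobenzaldehyde | O=Cc1c(F)cc(Br)cc1OCc9ccccc9 | intermediate
41 | 3,4,5-tris(benzyloxy)phenol | Oc1cc(OCc9ccccc9)c(OCc9ccccc9)c(OCc9ccccc9)c1 | intermediate
42 | 2-(benzyloxy)-4-bromo-6-[3,4,5-tris(benzyloxy)phenoxy]benzaldehyde | O=Cc6c(OCc9ccccc9)cc(Br)cc6Oc7cc(OCc9ccccc9)c(OCc9ccccc9)c(OCc9ccccc9)c7 | intermediate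
43 | 2-(benzyloxy)-4-(ArABCDE-oxy)-6-[3,4,5-tris(benzyloxy)phenoxy]benzaldehyde | O=Cc6c(OCc9ccccc9)cc(Oc5c(Oc4c(OCc9ccccc9)cc(Oc3c(Oc1cc(Oc2c(OCc9ccccc9)cc(OCc9ccccc9)cc2OCc9ccccc9)cc(OCc9ccccc9)c1OCc9ccccc9)cc(OCc9ccccc9)c(OCc9ccccc9)c3OCc9ccccc9)cc4OCc9ccccc9)cc(OCc9ccccc9)c(OCc9ccccc9)c5OCc9ccccc9)cc6Oc7cc(OCc9ccccc9)c(OCc9ccccc9)c(OCc9ccccc9)c7 | intermediate
44 | formate of 45 | O=COc6c(OCc9ccccc9)cc(Oc5c(Oc4c(OCc9ccccc9)cc(Oc3c(Oc1cc(Oc2c(OCc9ccccc9)cc(OCc9ccccc9)cc2OCc9ccccc9)cc(OCc9ccccc9)c1OCc9ccccc9)cc(OCc9ccccc9)c(OCc9ccccc9)c3OCc9ccccc9)cc4OCc9ccccc9)cc(OCc9ccccc9)c(OCc9ccccc9)c5OCc9ccccc9)cc6Oc7cc(OCc9ccccc9)c(OCc9ccccc9)c(OCc9ccccc9)c7 | intermediate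
45 | 2-(benzyloxy)-4-(ArABCDE-oxy)-6-[3,4,5-tris(benzyloxy)phenoxy]phenol | Oc6c(OCc9ccccc9)cc(Oc5c(Oc4c(OCc9ccccc9)cc(Oc3c(Oc1cc(Oc2c(OCc9ccccc9)cc(OCc9ccccc9)cc2OCc9ccccc9)cc(OCc9ccccc9)c1OCc9ccccc9)cc(OCc9ccccc9)c(OCc9ccccc9)c3OCc9ccccc9)cc4OCc9ccccc9)cc(OCc9ccccc9)c(OCc9ccccc9)c5OCc9ccccc9)cc6Oc7cc(OCc9ccccc9)c(OCc9ccccc9)c(OCc9ccccc9)c7 | intermediate
46 | CNP0137585.0 (achiral) | Oc1cc(O)c(Oc2cc(O)c(O)c(Oc3cc(O)c(O)c(O)c3Oc3cc(O)c(Oc4cc(O)c(O)c(O)c4Oc4cc(O)c(O)c(Oc5cc(O)c(O)c(O)c5)c4)c(O)c3)c2)c(O)c1 | target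

## Step count and risks

Total steps: 26. Longest linear sequence: 18 (steps 1, 2, 4–8, 10–13, 15, 16, 19, 20, 24–26).

**Step 11.**
- Risk: the ring-opened ketene may be consumed by intermolecular capture. The acetal may be lost at the reaction temperature. The very electron-rich phenol may oxidise as it forms.
- Fallback: ring C is brought in as a preformed arene instead of being built. It sets out from phenol 9 and bromoaldehyde 36, which are joined by copper-catalysed Ullmann etherification (CuI, picolinic acid, K3PO4, DMSO) to give 2,3,4-tris(benzyloxy)-6-(ArAB-oxy)benzaldehyde F1. Baeyer–Villiger oxidation with mCPBA gives the ArABC formate F2, and methanolysis of F2 comes back to the route at phenol 26.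

**Step 10.**
- Risk: O-alkylation of the crowded tertiary lithium alkoxide may be slow, so that the alkoxide decomposes on warming before it is capped.
- Fallback: the two hydroquinone oxygens are told apart by sterics instead of by a cap. It sets out from alkoxide 20, which is protonated with water at −78 °C to give the tertiary alcohol rac-4-[1-(ArAB-oxy)vinyl]-2,3-bis(benzyloxy)-4-hydroxycyclobut-2-en-1-one F3. Heating F3 in degassed toluene should give, by the same electrocyclic sequence, 2,3-bis(benzyloxy)-5-(ArAB-oxy)benzene-1,4-diol F4. One equivalent of BnBr with K2CO3 in acetone should alkylate the less hindered hydroxyl next to the CH, which comes back to the route at phenol 26.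

**Step 8.**
- Risk: regiocontrol may be poor, with tin delivered in part to the terminal carbon, and the acid-sensitive stannane may undergo protodestannylation on purification.
- Fallback: the tin chemistry is replaced by ionic hydrohalogenation. It sets out from ynol ether 15. HBr made from Me3SiBr and MeOH in CH2Cl2 at −78 °C protonates the terminal carbon, and bromide captures the oxygen-stabilised cation to give 1-bromovinyl ArAB ether F5. Bromine–lithium exchange with t-BuLi (2 equiv) in THF at −78 °C comes back to the route at vinyllithium 19.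

Further compounds
F1 | step 11 | 2,3,4-tris(benzyloxy)-6-(ArAB-oxy)benzaldehyde | O=Cc3c(Oc1cc(Oc2c(OCc9ccccc9)cc(OCc9ccccc9)cc2OCc9ccccc9)cc(OCc9ccccc9)c1OCc9ccccc9)cc(OCc9ccccc9)c(OCc9ccccc9)c3OCc9ccccc9
F2 | step 11 | ArABC formate | O=COc3c(Oc1cc(Oc2c(OCc9ccccc9)cc(OCc9ccccc9)cc2OCc9ccccc9)cc(OCc9ccccc9)c1OCc9ccccc9)cc(OCc9ccccc9)c(OCc9ccccc9)c3OCc9ccccc9
F3 | step 10 | rac-4-[1-(ArAB-oxy)vinyl]-2,3-bis(benzyloxy)-4-hydroxycyclobut-2-en-1-one | C=C(Oc1cc(Oc2c(OCc9ccccc9)cc(OCc9ccccc9)cc2OCc9ccccc9)cc(OCc9ccccc9)c1OCc9ccccc9)C3(O)C(OCc9ccccc9)=C(OCc9ccccc9)C3=O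
F4 | step 10 | 2,3-bis(benzyloxy)-5-(ArAB-oxy)benzene-1,4-diol | Oc3cc(Oc1cc(Oc2c(OCc9ccccc9)cc(OCc9ccccc9)cc2OCc9ccccc9)cc(OCc9ccccc9)c1OCc9ccccc9)c(O)c(OCc9ccccc9)c3OCc9ccccc9
F5 | step 8 | 1-bromovinyl ArAB ether | C=C(Br)Oc1cc(Oc2c(OCc9ccccc9)cc(OCc9ccccc9)cc2OCc9ccccc9)cc(OCc9ccccc9)c1OCc9ccccc9
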